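## Retrosynthetic overview

1. The butenolide is made last, by Pd-catalysed carbonylative lactonisation of a Z-γ-iodoallylic alcohol that comes from hydroalumination–iodination of a side-chain propargylic alcohol.
2. The equatorial 3-OH and 7-OH come from hydride reduction of a 3,7-dione; the C7 oxygen comes from allylic oxidation of the 8(17)-alkene, and the C19 CH2OH from the C4 ester.
3. Rings A and then B are closed in one operation by an enantioselective amine-catalysed oxidative radical bicyclisation of an acyclic (E,E)-dienyl α-methyl β-keto ester, which sets C4, C5, C9 and C10.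
4. The acyclic precursor comes from ethyl acetoacetate dianion, an allylic bromide and MeI; the bromide comes from geranyl bromide, propargyl dianion, formaldehyde and SeO2 oxidation of the terminal E-methyl group.

Assumption: labdane numbering (C1–C20) is used for all decalin compounds, and radicals and metal-bound species inside catalytic cycles are described in the Why lines without compound numbers.

## Route

Step 1
Reactants: 1 propargyl bromide; 2 geranyl bromide
Product: 6 (6E)-7,11-dimethyldodeca-6,10-dien-2-yn-1-yl pivalate, via 1,3-dilithiopropyne 3 (not isolated), via lithium acetylide 4 (not isolated), via lithium alkoxide 5 (not isolated)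
Conditions: 1, n-BuLi (2 equiv), TMEDA, Et2O/hexane, –78 °C; 2, THF, –78 to 0 °C; (CH2O)n, 0 to 25 °C; PivCl, 0 °C
Reagents that add atoms: formaldehyde (as paraformaldehyde) C=O; pivaloyl chloride CC(C)(C)C(=O)Cl
Why: the propargyl dianion is alkylated at its sp3 carbon by the allylic bromide (SN2, E-alkene retained), and the remaining acetylide is hydroxymethylated and O-acylated in the same flask (sequential dianion alkylation/acetylide addition).

Step 2
Reactants: 6 (6E)-7,11-dimethyldodeca-6,10-dien-2-yn-1-yl pivalate
Product: 7 (6E,10E)-12-hydroxy-7,11-dimethyldodeca-6,10-dien-2-yn-1-yl pivalate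
Conditions: SeO2 (0.4 equiv), t-BuOOH, salicylic acid (cat.), CH2Cl2, 0 to 25 °C
Reagents that add atoms: selenium dioxide O=[Se]=O (catalytic oxygen carrier); tert-butyl hydroperoxide CC(C)(C)OO (terminal oxygen source)
Why: SeO2 allylic oxidation (ene reaction then [2,3]-sigmatropic shift) selects the E-methyl of the terminal trisubstituted alkene, as in geranyl and farnesyl esters, and gives the E-allylic alcohol.

Step 3
Reactants: 7 (6E,10E)-12-hydroxy-7,11-dimethyldodeca-6,10-dien-2-yn-1-yl pivalate
Product: 8 (6E,10E)-12-bromo-7,11-dimethyldodeca-6,10-dien-2-yn-1-yl pivalate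
Conditions: CBr4, PPh3, CH2Cl2, –20 to 0 °C
Reagents that add atoms: carbon tetrabromide BrC(Br)(Br)Br
Why: Appel bromination of a primary allylic alcohol proceeds without allylic shift or loss of alkene geometry.

Step 4
Reactants: 8 (6E,10E)-12-bromo-7,11-dimethyldodeca-6,10-dien-2-yn-1-yl pivalate; 9 ethyl acetoacetate
Product: 12 ethyl (6E,10E)-2,6,10-trimethyl-3-oxo-16-(pivaloyloxy)hexadeca-6,10-dien-14-ynoate, via acetoacetate dianion 10 (not isolated), via sodium enolate 11 (not isolated)
Conditions: 9, NaH, THF, 0 °C; n-BuLi, 0 °C; 8, –78 to 0 °C; then MeI, 0 to 25 °C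
Reagents that add atoms: iodomethane CI
Why: Weiler dianion γ-alkylation by the allylic bromide is followed by C-methylation of the resulting β-keto ester enolate; the new C2 centre is enolisable and is carried as the racemate.

Step 5
Reactants: 12 ethyl (6E,10E)-2,6,10-trimethyl-3-oxo-16-(pivaloyloxy)hexadeca-6,10-dien-14-ynoate
Product: 15 ethyl (4S,5S,9R,10S)-3-oxo-15-pivaloyloxy-16-norlabd-8(17)-en-13-yn-19-oate, via enaminoester 13 (not isolated), via bicyclic ketimine 14 (not isolated)
Conditions: H2NCH(t-Bu)CH2NEt2·TfOH (20 mol %; whichever enantiomer gives the drawn 4S configuration), 4CzIPN (2 mol %), Co(dmgH)2(py)Cl (5 mol %), MeCN/CH2Cl2 2:1 (0.02 M), 450 nm LEDs, 20 °C, Ar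
Reagents that add atoms: none
Why: Proposed new method: enantioselective amine-catalysed oxidative radical polyene bicyclisation, in which the primary amine of the tert-leucine-derived diamine condenses with the ketone of 12 to enaminoester 13 (erasing the labile C4 centre), photoexcited 4CzIPN (about +1.35 V vs SCE) oxidises only this enamine (about +1.0 V) and neither the free keto ester nor the alkenes, the pendant NEt2 removes the N–H proton to leave a neutral electrophilic α-imino radical that closes 6-endo onto C5 and then from C10 onto C9 through a chair–chair array with the ester anti to nitrogen (hence axial and cis to the C10 methyl, as for the free β-keto ester radical), the tert-butyl group beside C2 forcing the C1–C2 tether onto the opposite face (model: the catalyst enantiomer decides the C4 configuration, and the (E,E)-diene relays this to C5, C10 and C9), and divalent cobalt from the cobaloxime abstracts a methyl hydrogen from the tertiary C8 radical to give the exocyclic alkene with H2 evolution before ketimine 14 is hydrolysed by the water released at the start; the closest known reaction types are the racemic Mn(OAc)3/Cu(OAc)2 oxidative cyclisation of α-methyl β-keto ester polyenes and chiral primary-amine/photoredox/cobaloxime α-imino-radical couplings of β-keto esters with activated alkenes, neither shown for an enantioselective bicyclisation onto unactivated alkenes.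

Step 6
Reactants: 15 ethyl (4S,5S,9R,10S)-3-oxo-15-pivaloyloxy-16-norlabd-8(17)-en-13-yn-19-oate
Product: 17 ethyl (4S,5S,9S,10S)-3,7-dioxo-15-pivaloyloxy-16-norlabd-8(17)-en-13-yn-19-oate, via axial carbinol 16 (not isolated)
Conditions: SeO2 (0.5 equiv), t-BuOOH (in decane), CH2Cl2, 25 °C; then Dess–Martin periodinane, NaHCO3, 25 °C
Reagents that add atoms: selenium dioxide O=[Se]=O (catalytic oxygen carrier); tert-butyl hydroperoxide CC(C)(C)OO (terminal oxygen source)
Why: SeO2 ene/[2,3] allylic oxidation of the exocyclic alkene puts oxygen on C7 as the axial (7S) carbinol 16, and Dess–Martin oxidation in the same flask turns it into the exocyclic enone so that C7 can be reset by hydride.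

Step 7
Reactants: 17 ethyl (4S,5S,9S,10S)-3,7-dioxo-15-pivaloyloxy-16-norlabd-8(17)-en-13-yn-19-oate
Product: 18 ethyl (3R,4S,5S,7R,9S,10S)-3,7-dihydroxy-15-pivaloyloxy-16-norlabd-8(17)-en-13-yn-19-oate
Conditions: NaBH4, CeCl3·7H2O, MeOH/THF, –78 to –20 °C
Reagents that add atoms: none
Why: Luche 1,2-reduction delivers hydride axially at C7 (only the axial hydrogens of C5 and C9 lie on that face) and at C3 (face anti to the axial ester), giving both equatorial alcohols (7R, 3R) while the esters and alkyne survive.

Step 8
Reactants: 18 ethyl (3R,4S,5S,7R,9S,10S)-3,7-dihydroxy-15-pivaloyloxy-16-norlabd-8(17)-en-13-yn-19-oate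
Product: 21 (3R,4R,5S,7R,9S,10S,13Z)-13-iodo-16-norlabda-8(17),13-diene-3,7,15,19-tetraol, via alkynyl tetraol 19 (not isolated), via vinylalanate 20 (not isolated)
Conditions: NaAlH2(OCH2CH2OMe)2 (Red-Al, excess), THF, 0 to 25 °C; EtOAc, –78 °C; I2, THF, –78 °C; Rochelle salt work-up
Reagents that add atoms: iodine II
Why: the aluminium hydride reduces the ethyl ester to the C19 carbinol and cleaves the pivalate, the freed propargylic alkoxide directs trans-hydroalumination with aluminium on C13, and iodinolysis with retention gives the Z-γ-iodoallylic alcohol (alkoxide-directed hydroalumination–iodination).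

Step 9
Reactants: 21 (3R,4R,5S,7R,9S,10S,13Z)-13-iodo-16-norlabda-8(17),13-diene-3,7,15,19-tetraol
Product: 22 7R-hydroxy-14-deoxyandrographolide, (3R,4R,5S,7R,9S,10S)-3,7,19-trihydroxylabda-8(17),13-dien-16,15-olide
Conditions: PdCl2(PPh3)2 (5 mol %), CO (1 atm), K2CO3, THF, 25–45 °C
Reagents that add atoms: carbon monoxide [C-]#[O+]
Why: zerovalent palladium inserts into the vinyl C–I bond, CO insertion gives an acylpalladium that is captured by the cis CH2OH to close the α-substituted butenolide (carbonylative lactonisation of a Z-iodoallylic alcohol), and no stereocentre is touched.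

## Compound list

1 | propargyl bromide (3-bromoprop-1-yne) | C#CCBr | starting material
2 | geranyl bromide, (2E)-1-bromo-3,7-dimethylocta-2,6-diene | CC(C)=CCC/C(C)=C/CBr | starting material
3 | 1,3-dilithiopropyne | [Li]CC#C[Li] | intermediate
4 | lithium acetylide of (5E)-6,10-dimethylundeca-5,9-dien-1-yne | CC(C)=CCC/C(C)=C/CCC#C[Li] | intermediate
5 | lithium alkoxide of (6E)-7,11-dimethyldodeca-6,10-dien-2-yn-1-ol | CC(C)=CCC/C(C)=C/CCC#CCO[Li] | intermediate
6 | (6E)-7,11-dimethyldodeca-6,10-dien-2-yn-1-yl pivalate | CC(C)=CCC/C(C)=C/CCC#CCOC(=O)C(C)(C)C | intermediate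
7 | (6E,10E)-12-hydroxy-7,11-dimethyldodeca-6,10-dien-2-yn-1-yl pivalate | OC/C(C)=C/CC/C(C)=C/CCC#CCOC(=O)C(C)(C)C | intermediate
8 | (6E,10E)-12-bromo-7,11-dimethyldodeca-6,10-dien-2-yn-1-yl pivalate | BrC/C(C)=C/CC/C(C)=C/CCC#CCOC(=O)C(C)(C)C | intermediate
9 | ethyl acetoacetate | CCOC(=O)CC(C)=O | starting material
10 | sodium lithium dianion of ethyl acetoacetate | [CH2-]C([O-])=CC(=O)OCC.[Na+].[Li+] | intermediate
11 | sodium enolate of ethyl (6E,10E)-6,10-dimethyl-3-oxo-16-(pivaloyloxy)hexadeca-6,10-dien-14-ynoate | CCOC(=O)C=C([O-])CC/C(C)=C/CC/C(C)=C/CCC#CCOC(=O)C(C)(C)C.[Na+] | intermediate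
12 | ethyl (6E,10E)-2,6,10-trimethyl-3-oxo-16-(pivaloyloxy)hexadeca-6,10-dien-14-ynoate (racemic at the enolisable C2) | CCOC(=O)C(C)C(=O)CC/C(C)=C/CC/C(C)=C/CCC#CCOC(=O)C(C)(C)C | intermediate
13 | Z-enaminoester of 12 with N1,N1-diethyl-3,3-dimethylbutane-1,2-diamine (NH on C3, C3=C4 double bond, N cis to the ester; diamine stereocentre left unspecified in the SMILES of 13 and 14) | CCOC(=O)/C(C)=C(\NC(CN(CC)CC)C(C)(C)C)CC/C(C)=C/CC/C(C)=C/CCC#CCOC(=O)C(C)(C)C | intermediate
14 | C3 ketimine of 15 with the same diamine | C=C1CC[C@@H]2[C@](C)(C(=O)OCC)C(=NC(CN(CC)CC)C(C)(C)C)CC[C@@]2(C)[C@@H]1CCC#CCOC(=O)C(C)(C)C | intermediate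
15 | ethyl (4S,5S,9R,10S)-3-oxo-15-pivaloyloxy-16-norlabd-8(17)-en-13-yn-19-oate (trans-decalin; CO2Et axial on C4 and cis to the C10 methyl; C9 side chain equatorial) | C=C1CC[C@@H]2[C@](C)(C(=O)OCC)C(=O)CC[C@@]2(C)[C@@H]1CCC#CCOC(=O)C(C)(C)C | intermediate
16 | ethyl (4S,5S,7S,9S,10S)-7-hydroxy-3-oxo-15-pivaloyloxy-16-norlabd-8(17)-en-13-yn-19-oate (7-OH axial) | C=C1[C@@H](O)C[C@@H]2[C@](C)(C(=O)OCC)C(=O)CC[C@@]2(C)[C@@H]1CCC#CCOC(=O)C(C)(C)C | intermediate
17 | ethyl (4S,5S,9S,10S)-3,7-dioxo-15-pivaloyloxy-16-norlabd-8(17)-en-13-yn-19-oate | C=C1C(=O)C[C@@H]2[C@](C)(C(=O)OCC)C(=O)CC[C@@]2(C)[C@@H]1CCC#CCOC(=O)C(C)(C)C | intermediate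
18 | ethyl (3R,4S,5S,7R,9S,10S)-3,7-dihydroxy-15-pivaloyloxy-16-norlabd-8(17)-en-13-yn-19-oate (both OH equatorial) | C=C1[C@H](O)C[C@@H]2[C@](C)(C(=O)OCC)[C@H](O)CC[C@@]2(C)[C@@H]1CCC#CCOC(=O)C(C)(C)C | intermediate
19 | (3R,4R,5S,7R,9S,10S)-16-norlabd-8(17)-en-13-yne-3,7,15,19-tetraol (present as aluminium alkoxides) | C=C1[C@H](O)C[C@@H]2[C@](C)(CO)[C@H](O)CC[C@@]2(C)[C@@H]1CCC#CCO | intermediate
20 | sodium Z-vinylalanate of 19: five-membered ring Al–C13=C14–C15–O, two 2-methoxyethoxy groups on aluminium (other hydroxyls drawn free) | C=C1[C@H](O)C[C@@H]2[C@](C)(CO)[C@H](O)CC[C@@]2(C)[C@@H]1CCC1=CCO[Al-]1(OCCOC)OCCOC.[Na+] | intermediate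
21 | (3R,4R,5S,7R,9S,10S,13Z)-13-iodo-16-norlabda-8(17),13-diene-3,7,15,19-tetraol | C=C1[C@H](O)C[C@@H]2[C@](C)(CO)[C@H](O)CC[C@@]2(C)[C@@H]1CC/C(I)=C/CO | intermediate
22 | 7R-hydroxy-14-deoxyandrographolide, (3R,4R,5S,7R,9S,10S)-3,7,19-trihydroxylabda-8(17),13-dien-16,15-olide | C=C1[C@H](O)C[C@@H]2[C@](C)(CO)[C@H](O)CC[C@@]2(C)[C@@H]1CCC1=CCOC1=O | target

## Step count and risks

Total step count: 9. Longest linear sequence: 9 steps (from 1 and 2 to 22).

**First risk, step 5 (the proposed new step).**
- What can go wrong: the hindered α-methyl β-keto ester may condense slowly with the amine; an N–H···ester hydrogen bond in the radical could put the ester equatorial (C4 epimer); the enantioselectivity rests on a steric model only; the cobalt hydride could isomerise the exocyclic alkene; and the product ketone could be over-oxidised through its C2 enamine.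
- Fallback with known chemistry: it sets out from 12. Mn(OAc)3·2H2O (2 equiv) and Cu(OAc)2·H2O (1 equiv) in AcOH at 25–50 °C (oxidative free-radical cyclisation with trivalent manganese and divalent copper) give the same bicyclic keto ester with the axial ester and exocyclic alkene, but as the racemate, i.e. 15 together with the mirror-image keto ester F1.
- A kinetic resolution with (R)-Me-CBS oxazaborolidine and BH3·SMe2 (about 0.6 equiv hydride, THF, –20 °C) then reduces F1, for which catalyst and axial hydride delivery are matched, to the ent-series equatorial carbinol F2.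
- Compound 15 would need equatorial attack on the face screened by the axial ester and the C10 methyl, so it is left unreacted, separated by chromatography, and comes back to the route at 15.

**Second risk, step 8.**
- What can go wrong: four alkoxides form on one molecule, the neopentyl ester must be reduced before hydroalumination, the aluminium must go to C13, and iodine could attack the allylic alcohol/alkene.
- Fallback: it sets out from 18. i-Bu2AlH (CH2Cl2, –78 to 0 °C) reduces the ethyl ester and the pivalate without touching the alkyne and gives tetraol 19, now isolated (no new compound, F0).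
- Direct cyclocarbonylation of this 2-alkyn-1-ol with Pd2(dba)3·CHCl3 and 1,4-bis(diphenylphosphino)butane under CO/H2 in CH2Cl2 at 95 °C puts the carbonyl on C13 and closes the butenolide, so the fallback comes back at 22 without the vinyl iodide.

**Third risk, step 6.**
- What can go wrong: SeO2 could attack C9–H or the propargylic CH2 groups, and the exocyclic enone 17 can slip into conjugation with C9 if handled with base, so it is used at once in step 7.
- Fallback: it sets out from 15. PhSeCl (CH2Cl2, –78 °C, then pyridine, 25 °C) adds to the exocyclic alkene and loses HCl to give the allylic selenide F3 (PhSe on C17, alkene moved to C7=C8).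
- H2O2/pyridine at 0 °C oxidises F3 to the selenoxide, whose [2,3]-sigmatropic shift and hydrolysis restore the exocyclic alkene with oxygen on C7, giving carbinol 16 as an isolated compound.
- Dess–Martin oxidation then gives the enone, and the fallback comes back at 17.

## Further compounds

F1 | step 5 | ethyl (4R,5R,9S,10R)-3-oxo-15-pivaloyloxy-16-norlabd-8(17)-en-13-yn-19-oate (mirror image of 15, formed with 15 as the racemate) | C=C1CC[C@H]2[C@@](C)(C(=O)OCC)C(=O)CC[C@]2(C)[C@H]1CCC#CCOC(=O)C(C)(C)C
F2 | step 5 | ethyl (3S,4R,5R,9S,10R)-3-hydroxy-15-pivaloyloxy-16-norlabd-8(17)-en-13-yn-19-oate (equatorial carbinol of the mirror-image series) | C=C1CC[C@H]2[C@@](C)(C(=O)OCC)[C@@H](O)CC[C@]2(C)[C@H]1CCC#CCOC(=O)C(C)(C)C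
F3 | step 6 | ethyl 3-oxo-17-(phenylselanyl)-15-pivaloyloxy-16-norlabd-7-en-13-yn-19-oate with C4, C5, C9 and C10 as in 15 | c1ccccc1[Se]CC2=CC[C@@H]3[C@](C)(C(=O)OCC)C(=O)CC[C@@]3(C)[C@@H]2CCC#CCOC(=O)C(C)(C)C
F0 | step 8 | none | none
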